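**Plan**

- Each half is numbered as a drimane (ring A = C1–C5 and C10, ring B = C5–C10, C11/C11' = the linking CH2 groups). The retrosynthesis cuts the C8–CH3 bonds and C8=C9 alkenes back to C8 ketones, then both C6–C7 bonds of rings B, then both C9–C10 bonds. This leaves adipic acid (C8–C9–C11–C11'–C9'–C8') and two β-cyclogeranyl units (ring A plus C6).
- Forward: both preformed rings A are joined to the adipate chain at C9–C10 by a double Ireland–Claisen rearrangement. The acids become iodomethyl ketones (C7), both rings B close in one operation (10 → 11), and the C8 methyls and tetrasubstituted alkenes come last.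
- Enabling feature: in each half C6 and C7 link the ring-fusion carbon C5 to C8, the neighbour of C9. Ring B is therefore the adduct of an α-keto radical at C7 and an exocyclic C5=C6 methylene on ring A, and this closure also creates C5–H.
- Stereochemistry: both C10 centres come from a C2-symmetric chiral boron controller in the Claisen step; a single mismatched shift gives a separable diastereomer, so the C2-symmetric product is enriched. Both C5 centres come from hydrogen-atom transfer to the ring-fusion radical anti to the axial C10 methyl. C9 and C8 are transient.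

Key step: step 6

Assumption: the step 3 controller is the bromoborane made from N,N'-[(1R,2R)-1,2-diphenylethane-1,2-diyl]bis[3,5-bis(trifluoromethyl)benzenesulfonamide] and BBr3, and its (R,R) form is assumed to favour the chair that gives the (R)-configured quaternary carbons of 7; if the sense proves opposite, the (S,S) reagent is used with nothing else changed.

**Step 1**
Reactants: 1 β-cyclocitral (2,6,6-trimethylcyclohex-1-ene-1-carbaldehyde)
Product: 2 β-cyclogeraniol [(2,6,6-trimethylcyclohex-1-en-1-yl)methanol]
Conditions: NaBH4, MeOH, 0 °C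
Reagents that add atoms: none
Why: Borohydride 1,2-reduction of the hindered conjugated aldehyde should give the primary allylic alcohol cleanly, and no stereocentre is formed.

**Step 2**
Reactants: 2 β-cyclogeraniol (2 equiv); 3 adipoyl chloride (hexanedioyl dichloride)
Product: 4 bis[(2,6,6-trimethylcyclohex-1-en-1-yl)methyl] hexanedioate
Conditions: Et3N, DMAP (cat.), CH2Cl2, 0 °C → rt
Reagents that add atoms: none
Why: DMAP-catalysed acylation of the primary allylic alcohol by the diacid chloride joins both ring A units to the six-carbon chain under basic conditions that do not ionise the allylic C–O bond.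

**Step 3**
Reactants: 4 bis[(2,6,6-trimethylcyclohex-1-en-1-yl)methyl] hexanedioate
Product: 7 (2R,5R)-2,5-bis[(1R)-1,3,3-trimethyl-2-methylidenecyclohexyl]hexanedioic acid, via bis(boron ketene acetal) 5 (not isolated), via bis(acyloxyborane) 6 (not isolated)
Conditions: (R,R)-bis-sulfonamide, BBr3, CH2Cl2, rt, then evaporation (bromoborane, 2.2 equiv); 4, i-Pr2NEt, CH2Cl2, −78 °C, then −20 °C → 4 °C; H2O work-up, crystallisation
Reagents that add atoms: none
Why: In this enantioselective Ireland–Claisen rearrangement each ester is soft-enolised to a chiral boron ketene acetal that is inert toward the second ester group, its chair [3,3] shift moves the chain α-carbon (C9) onto the methyl-bearing ring carbon (C10) and turns C5–C6 into the exocyclic methylene, the C2-symmetric diazaborolidine selects one enolate face and so fixes both C10 quaternary centres as R, and the C9 configuration shown (chain cis to the boryloxy group, equatorial in the chair) is erased later.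

**Step 4**
Reactants: 7 (2R,5R)-2,5-bis[(1R)-1,3,3-trimethyl-2-methylidenecyclohexyl]hexanedioic acid
Product: 8 (3R,6R)-3,6-bis[(1R)-1,3,3-trimethyl-2-methylidenecyclohexyl]octane-2,7-dione
Conditions: MeLi (6 equiv), Et2O–THF, 0 °C → rt; inverse quench into cold 1 M HCl
Reagents that add atoms: methyllithium, C[Li]
Why: Addition of the small organolithium to the lithium carboxylates (ketone synthesis from carboxylic acids) stops at the geminal dialkoxides, which release the methyl ketones (C7) only on the inverse quench, while C10 is untouched and any C9 epimerisation would be without consequence.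

**Step 5**
Reactants: 8 (3R,6R)-3,6-bis[(1R)-1,3,3-trimethyl-2-methylidenecyclohexyl]octane-2,7-dione
Product: 10 (3R,6R)-1,8-diiodo-3,6-bis[(1R)-1,3,3-trimethyl-2-methylidenecyclohexyl]octane-2,7-dione, via bis(trimethylsilyl enol ether) 9 (not isolated)
Conditions: LDA, TMSCl (present from the start), THF, −78 °C; pentane filtration; NIS, THF, −78 → 0 °C, dark
Reagents that add atoms: N-iodosuccinimide, O=C1CCC(=O)N1I
Why: Kinetic deprotonation by LDA should occur at the methyl groups and not at the hindered C9 methines, immediate silylation prevents aldol reaction between the two ketone arms, and electrophilic α-iodination of the terminal silyl enol ethers by NIS should be much faster than attack on the 1,1-disubstituted alkenes.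

**Step 6**
Reactants: 10 (3R,6R)-1,8-diiodo-3,6-bis[(1R)-1,3,3-trimethyl-2-methylidenecyclohexyl]octane-2,7-dione
Product: 11 1,2-bis[(1R,4aS,8aS)-5,5,8a-trimethyl-2-oxodecahydronaphthalen-1-yl]ethane
Conditions: Bu3SnH (2.5 equiv) and AIBN (0.2 equiv) added by syringe pump over 8 h, PhH (0.005 M), 80 °C; KF work-up
Reagents that add atoms: none
Why: Bu3Sn• abstracts iodine from each iodomethyl ketone to give an electrophilic α-keto radical at C7, which adds to the unhindered CH2 terminus (C6) of the electron-rich exocyclic C5=C6 alkene; the tertiary C5 radical then takes hydrogen from Bu3SnH (or iodine from unreacted 10, followed by tin-mediated reduction) and Bu3Sn• carries the chain. The closest known reaction type is the tin hydride mediated cyclisation of 2-oxohex-5-enyl radicals from α-iodo ketones to cyclohexanones. Each ring B (C5–C6–C7–C8–C9–C10) closes in the 6-endo-trig mode, the two closures are independent, and 5-exo attack is excluded because C5 is fully substituted and lies between the quaternary C4 and C10. Each new C5 stereocentre is set in the hydrogen transfer: the β-face of the ring-fusion radical is screened by the axial C10 methyl and the axial C4 methyl, so hydrogen should arrive on the α-face and give the trans-decalin, while C10 is untouched and either C9 epimer would serve. The step needs ring closure to outrun direct reduction of the C7 radical, which is secured by slow stannane addition at high dilution and by the polarity match between the electrophilic radical and the 1,1-disubstituted alkene.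

**Step 7**
Reactants: 11 1,2-bis[(1R,4aS,8aS)-5,5,8a-trimethyl-2-oxodecahydronaphthalen-1-yl]ethane
Product: 12 1,2-bis[(1R,2S,4aS,8aS)-2-hydroxy-2,5,5,8a-tetramethyldecahydronaphthalen-1-yl]ethane
Conditions: MeLi, CeCl3 (anhydrous), THF, −78 °C; aq. NH4Cl
Reagents that add atoms: methyllithium, C[Li] (delivered as MeCeCl2, C[Ce](Cl)Cl)
Why: The weakly basic organocerium reagent should add to the hindered, enolisable C8 ketones instead of deprotonating them (organocerium carbonyl addition), approaching from the equatorial α-direction away from the axial C10 methyl to give the axial 8β-alcohols, whose configuration is removed in the next step.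

**Step 8**
Reactants: 12 1,2-bis[(1R,2S,4aS,8aS)-2-hydroxy-2,5,5,8a-tetramethyldecahydronaphthalen-1-yl]ethane
Product: 13 1,2-bis[(4aS,8aS)-2,5,5,8a-tetramethyl-3,4,4a,5,6,7,8,8a-octahydronaphthalen-1-yl]ethane (target)
Conditions: TsOH·H2O (cat.), PhH, 50–60 °C, monitored and stopped at equilibrium
Reagents that add atoms: none
Why: Acid-catalysed E1 dehydration of the tertiary alcohols with equilibration of the alkene isomers (Zaitsev control) should end at the tetrasubstituted C8=C9 alkenes, the most stable double-bond position in this ring system, which removes the C8 and C9 stereocentres and leaves C5 and C10 untouched.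

**Compound list**

1 | β-cyclocitral (2,6,6-trimethylcyclohex-1-ene-1-carbaldehyde) | CC1=C(C=O)C(C)(C)CCC1 | starting material
2 | β-cyclogeraniol [(2,6,6-trimethylcyclohex-1-en-1-yl)methanol] | CC1=C(CO)C(C)(C)CCC1 | intermediate
3 | adipoyl chloride (hexanedioyl dichloride) | O=C(Cl)CCCCC(=O)Cl | starting material
4 | bis[(2,6,6-trimethylcyclohex-1-en-1-yl)methyl] hexanedioate | CC1=C(COC(=O)CCCCC(=O)OCC2=C(C)CCCC2(C)C)C(C)(C)CCC1 | intermediate
5 | bis(boron ketene acetal) of 4; each enol oxygen carries a (4R,5R)-4,5-diphenyl-1,3-bis[3,5-bis(trifluoromethyl)phenylsulfonyl]-1,3,2-diazaborolidin-2-yl group cis to the chain | CC1=C(CO/C(OB2N(S(=O)(=O)c3cc(C(F)(F)F)cc(C(F)(F)F)c3)[C@H](c3ccccc3)[C@@H](c3ccccc3)N2S(=O)(=O)c2cc(C(F)(F)F)cc(C(F)(F)F)c2)=C/CC/C=C(OB2N(S(=O)(=O)c3cc(C(F)(F)F)cc(C(F)(F)F)c3)[C@H](c3ccccc3)[C@@H](c3ccccc3)N2S(=O)(=O)c2cc(C(F)(F)F)cc(C(F)(F)F)c2)/OCC2=C(C)CCCC2(C)C)C(C)(C)CCC1 | intermediate (not isolated)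
6 | bis(acyloxyborane) of 7; each carboxyl oxygen carries the same (4R,5R)-diazaborolidin-2-yl group | C=C1C(C)(C)CCC[C@]1(C)[C@@H](CC[C@@H](C(=O)OB2N(S(=O)(=O)c3cc(C(F)(F)F)cc(C(F)(F)F)c3)[C@H](c3ccccc3)[C@@H](c3ccccc3)N2S(=O)(=O)c2cc(C(F)(F)F)cc(C(F)(F)F)c2)[C@@]1(C)CCCC(C)(C)C1=C)C(=O)OB1N(S(=O)(=O)c2cc(C(F)(F)F)cc(C(F)(F)F)c2)[C@H](c2ccccc2)[C@@H](c2ccccc2)N1S(=O)(=O)c1cc(C(F)(F)F)cc(C(F)(F)F)c1 | intermediate (not isolated)
7 | (2R,5R)-2,5-bis[(1R)-1,3,3-trimethyl-2-methylidenecyclohexyl]hexanedioic acid | C=C1C(C)(C)CCC[C@]1(C)[C@@H](CC[C@@H](C(=O)O)[C@@]1(C)CCCC(C)(C)C1=C)C(=O)O | intermediate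
8 | (3R,6R)-3,6-bis[(1R)-1,3,3-trimethyl-2-methylidenecyclohexyl]octane-2,7-dione | C=C1C(C)(C)CCC[C@]1(C)[C@@H](CC[C@@H](C(C)=O)[C@@]1(C)CCCC(C)(C)C1=C)C(C)=O | intermediate
9 | bis(trimethylsilyl enol ether) of 8: (3R,6R)-2,7-bis(trimethylsilyloxy)-3,6-bis[(1R)-1,3,3-trimethyl-2-methylidenecyclohexyl]octa-1,7-diene | C=C1C(C)(C)CCC[C@]1(C)[C@@H](CC[C@@H](C(=C)O[Si](C)(C)C)[C@@]1(C)CCCC(C)(C)C1=C)C(=C)O[Si](C)(C)C | intermediate (not isolated)
10 | (3R,6R)-1,8-diiodo-3,6-bis[(1R)-1,3,3-trimethyl-2-methylidenecyclohexyl]octane-2,7-dione | C=C1C(C)(C)CCC[C@]1(C)[C@@H](CC[C@@H](C(=O)CI)[C@@]1(C)CCCC(C)(C)C1=C)C(=O)CI | intermediate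
11 | 1,2-bis[(1R,4aS,8aS)-5,5,8a-trimethyl-2-oxodecahydronaphthalen-1-yl]ethane | C(C[C@H]1C(=O)CC[C@H]2C(C)(C)CCC[C@]12C)[C@H]1C(=O)CC[C@H]2C(C)(C)CCC[C@]12C | intermediate
12 | 1,2-bis[(1R,2S,4aS,8aS)-2-hydroxy-2,5,5,8a-tetramethyldecahydronaphthalen-1-yl]ethane | C(C[C@H]1[C@@](C)(O)CC[C@H]2C(C)(C)CCC[C@]12C)[C@H]1[C@@](C)(O)CC[C@H]2C(C)(C)CCC[C@]12C | intermediate
13 | 1,2-bis[(4aS,8aS)-2,5,5,8a-tetramethyl-3,4,4a,5,6,7,8,8a-octahydronaphthalen-1-yl]ethane (CNP0372467.1) | CC1=C(CCC2=C(C)CC[C@H]3C(C)(C)CCC[C@]23C)[C@@]2(C)CCCC(C)(C)[C@@H]2CC1 | target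

Total steps: 8. Longest linear sequence: 8 steps (from 1).

**Steps most likely to fail**

Step 3. The [3,3] shift of the bulky boron ketene acetals onto the tetrasubstituted ring alkene may be too slow, or the controller may discriminate the enolate faces poorly, so that mono-rearranged ester and mismatched diastereomers accumulate. The fallback sets out from 4 and returns at 7. Enolisation with LDA in THF–DMPU at −78 °C with TMSCl present from the start (to forestall Dieckmann closure) should give the bis(trimethylsilyl ketene acetal) F1. On warming to reflux this rearranges without a chiral controller to the bis(trimethylsilyl) ester F2. Aqueous acid frees the diacid stereoisomer mixture F3 (racemic C2 pair plus meso isomer), and the meso isomer is removed by crystallisation or chromatography. The racemate is resolved by crystallising the bis(1-phenylethylammonium) salt F4 (the amine enantiomer that gives the less soluble salt with 7 is used), and dilute HCl liberates 7.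

Step 6. Hydrogen transfer from the stannane may reach the C7 radical before ring closure, on one or both sides, or hydrogen may be delivered to both faces of the C5 radical. The fallback sets out from 10 and returns at 11. Iodine atom-transfer cyclisation with catalytic (Bu3Sn)2 under sunlamp irradiation in PhH, with no hydride present, lets the C7 radical persist until it closes and should give the bis(tertiary iodide) F5. DBU removes HI to give the bis(C5=C6 alkene) F6. Hydrogenation over Pd/C, which adds from the α-face opposite the axial C10 and C4 methyls, sets both trans ring fusions and gives 11.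

Step 8. The C8 cations may be diverted before equilibrium is reached: by incomplete migration of the trisubstituted and exocyclic alkene isomers, by capture of one C8 cation by the alkene of the other half (closing a fifth ring), or by backbone shifts. The fallback sets out from 11 and returns at 13. Tf2O with 2,6-di-tert-butyl-4-methylpyridine in CH2Cl2 should convert each ketone under equilibrating conditions into the more substituted enol triflate, giving the bis(enol triflate) F7 with both C8=C9 alkenes already in place. Fe(acac)3-catalysed cross-coupling with MeMgBr in THF–NMP then replaces both triflates by methyl and gives 13 with no acid-mediated alkene equilibration.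

**Further compounds**

F1 | step 3 | bis(trimethylsilyl ketene acetal) of 4 (chain cis to each silyloxy group) | CC1=C(CO/C(O[Si](C)(C)C)=C/CC/C=C(O[Si](C)(C)C)/OCC2=C(C)CCCC2(C)C)C(C)(C)CCC1
F2 | step 3 | bis(trimethylsilyl) 2,5-bis(1,3,3-trimethyl-2-methylidenecyclohexyl)hexanedioate (racemic C2 pair plus meso isomer) | C=C1C(C)(C)CCCC1(C)C(CCC(C(=O)O[Si](C)(C)C)C1(C)CCCC(C)(C)C1=C)C(=O)O[Si](C)(C)C
F3 | step 3 | 2,5-bis(1,3,3-trimethyl-2-methylidenecyclohexyl)hexanedioic acid (racemic C2 pair plus meso isomer) | C=C1C(C)(C)CCCC1(C)C(CCC(C(=O)O)C1(C)CCCC(C)(C)C1=C)C(=O)O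
F4 | step 3 | bis(1-phenylethylammonium) salt of 7 (amine stereocentres left unspecified in the SMILES) | C=C1C(C)(C)CCC[C@]1(C)[C@@H](CC[C@@H](C(=O)[O-])[C@@]1(C)CCCC(C)(C)C1=C)C(=O)[O-].CC([NH3+])c1ccccc1.CC([NH3+])c1ccccc1
F5 | step 6 | bis(tertiary iodide): C5-iodo analogue of 11 in both halves (C5 epimers) | C(C[C@H]1C(=O)CCC2(I)C(C)(C)CCC[C@]12C)[C@H]1C(=O)CCC2(I)C(C)(C)CCC[C@]12C
F6 | step 6 | bis(C5=C6 alkene): 5,6-didehydro analogue of 11 in both halves | C(C[C@H]1C(=O)CC=C2C(C)(C)CCC[C@]12C)[C@H]1C(=O)CC=C2C(C)(C)CCC[C@]12C
F7 | step 8 | bis(enol triflate): 1,2-bis[(4aS,8aS)-5,5,8a-trimethyl-2-(trifluoromethylsulfonyloxy)-3,4,4a,5,6,7,8,8a-octahydronaphthalen-1-yl]ethane | O=S(=O)(OC1=C(CCC2=C(OS(=O)(=O)C(F)(F)F)CC[C@H]3C(C)(C)CCC[C@]23C)[C@@]2(C)CCCC(C)(C)[C@@H]2CC1)C(F)(F)F
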